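**Retrosynthetic overview**
1. 16 ⇐ triol 15 (oxidation at C3/C22) ⇐ 14α,15α-epoxide 14 (trans-diaxial hydride opening gives C14–OH and C15–H) ⇐ diene diol 13.
2. 13 ⇐ tetracyclic diketone 11: C10=O → C10=CH2; C15=O next to C14–SO2Ph → C15=CH2 → sulfone-for-hydride allylic transposition → C14=C15–CH3.
3. 11 ⇐ acyclic tetraepoxide 8 by one two-fold epoxide-opening oxa-/carbacyclisation. All four rings form in this step: in each half the oxepane C–O bond (rings A, D) closes first through an epoxonium ion, then the enol carbon (C11, C14) closes the cyclohexane (rings B, C).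
4. 8 ⇐ C4 linker 7 (CO2tBu on C11, SO2Ph on C14; these two groups tell the halves apart) + two molecules of diepoxy amide 4 (double C-acylation).
5. 4 ⇐ geranyl bromide 1 + amide 2, then Shi epoxidation (source of C3, C6, C7, C18, C19, C22).

Locants: squalene-type backbone C1–C24 of the target. C2/C23 = OCMe2; C3/C22 = oxepane CH–O or C=O; C6/C19 = angular-methyl carbons; C7/C18 = ring-fusion CH–O; C10 = methylene-bearing carbon; C12–C13 = bridge; C14 = carbinol carbon; C15 = CH–CH3. Rings: A (oxepane O, C2–C7), B (C6–C11), C (C14–C19), D (oxepane O, C18–C23). β = face of the angular methyl of the same bicycle, α = the other face. In this numbering the target is 6S,7S,11R,14S,15S,18S,19R.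

Assumption: the presumed biosynthesis is the two-fold epoxide-opening cyclisation of a squalene 2,3:6,7:18,19:22,23-tetraepoxide (epoxonium ions opened at C6/C19 by C11/C14), and the L-series (ent-)Shi ketone gives the S epoxides (the D-fructose ketone gives the R series).

**Step 1**
Reactants: 1 geranyl bromide; 2 N-methoxy-N-methylacetamide
Product: 3 (4E)-N-methoxy-N,5,9-trimethyldeca-4,8-dienamide
Conditions: LiN(iPr)2, THF, −78 °C; then 1, −78 → −20 °C
Reagents that add atoms: none
Why: SN2 C-alkylation of the amide lithium enolate by the primary allylic bromide (enolate alkylation); the E double bond of 1 is not touched and no stereocentre is made.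

**Step 2**
Reactants: 3 (4E)-N-methoxy-N,5,9-trimethyldeca-4,8-dienamide
Product: 4 diepoxy amide (3S,6S,7S)
Conditions: ent-Shi ketone (30 mol%), KHSO5, K2CO3, Bu4NHSO4, MeCN–CH2(OMe)2–aq. Na2B4O7 buffer (pH 10.5), 0 °C
Reagents that add atoms: potassium peroxymonosulfate KHSO5, [K+].[O-]S(=O)(=O)OO
Why: Shi asymmetric epoxidation of both electron-rich trisubstituted alkenes; the chiral dioxirane (spiro transition state) adds oxygen to the same face of each alkene, setting C3, C6 and C7 as S.

**Step 3**
Reactants: 5 tert-butyl 5-bromopentanoate; 6 sodium benzenesulfinate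
Product: 7 tert-butyl 5-(phenylsulfonyl)pentanoate
Conditions: DMF, Bu4NI (cat.), 60 °C
Reagents that add atoms: none
Why: SN2 S-alkylation of the sulfinate by the primary bromide; no stereocentre.

**Step 4**
Reactants: 7 tert-butyl 5-(phenylsulfonyl)pentanoate; 4 diepoxy amide (2.1 equiv)
Product: 8 acyclic tetraepoxide bis(β-dicarbonyl) compound
Conditions: LiN(iPr)2 (2.2 equiv), THF, −78 °C (7 added to the base); then 4, −78 → −30 °C; AcOH
Reagents that add atoms: none
Why: double C-acylation (crossed Claisen type) of the ester-enolate/α-sulfonyl dianion by the Weinreb amide, whose chelated tetrahedral adducts stop over-addition; the two new CH centres (C11, C14) form as epimer mixtures and become enol carbons in step 5.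

**Step 5**
Reactants: 8 acyclic tetraepoxide bis(β-dicarbonyl) compound
Product: 10 tetracyclic keto ester keto sulfone bis(trimethylsilyl ether), via bis(silyl enol ether) 9 (not isolated)
Conditions: KN(SiMe3)2 (2.1 equiv), Me3SiCl, THF, −78 → 0 °C; solvent change to CH2Cl2; Me3SiOTf (20 mol%), 2,6-di-tert-butyl-4-methylpyridine, −78 °C
Reagents that add atoms: chlorotrimethylsilane, C[Si](C)(C)Cl
Why: Proposed new method: a two-directional version of the silyl-triflate-promoted tandem oxa-/carbacyclisation of polyepoxides ended by silyl enol ethers (closest known types: the one-directional epoxide-opening cascade with Mukaiyama-type enol silane termination, and tert-alkylation of silyl enol ethers that builds vicinal quaternary carbons), in which Me3SiOTf silylates each terminal epoxide, the neighbouring epoxide oxygen opens it at C2/C23 to a bicyclic epoxonium ion (oxepane C–O bond), and the enol carbon C11/C14 attacks the tertiary epoxonium carbon C6/C19 with inversion through a chair transition state, so that rings A/B and D/C are trans-fused (6β-Me/7α-H, 19β-Me/18α-H), C3, C7, C18 and C22 keep their epoxide configuration, and silyl transfer from the oxocarbenium ion regenerates the promoter.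

**Step 6**
Reactants: 10 tetracyclic keto ester keto sulfone bis(trimethylsilyl ether)
Product: 11 keto sulfone diol (C10 ketone with 11α-H; C15 ketone with C14–SO2Ph)
Conditions: CF3CO2H, CH2Cl2, 0 °C → rt; then PhMe, DBU (cat.), 80 °C
Reagents that add atoms: none
Why: acidolysis of the tert-butyl ester and the silyl ethers followed by β-keto acid decarboxylation; C11 is protonated under equilibrating conditions, which puts the C12 chain equatorial (11α-H, as in the target).

**Step 7**
Reactants: 11 keto sulfone diol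
Product: 12 bis(methylene) sulfone diol
Conditions: (C5H5)2Ti(CH3)2 (excess), PhMe–THF, 70 °C
Reagents that add atoms: dimethyltitanocene (C5H5)2Ti(CH3)2, [Ti+4].[CH3-].[CH3-].c1cc[cH-]c1.c1cc[cH-]c1
Why: Petasis methylenation of both ketones through the titanocene methylidene ([2+2]/retro-[2+2]); the reagent is not basic, so C11 is not epimerised and the α-quaternary keto sulfone is not cleaved.

**Step 8**
Reactants: 12 bis(methylene) sulfone diol
Product: 13 diene diol (C10 methylene; C14=C15 with 15-methyl)
Conditions: PdCl2(Ph2P(CH2)3PPh2) (5 mol%), LiEt3BH (excess), THF, 0 °C → rt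
Reagents that add atoms: none
Why: palladium-catalysed reductive desulfonylation of the tertiary allylic sulfone through a π-allyl complex of zerovalent palladium; hydride goes to the unhindered CH2 end, which moves the double bond to C14=C15 and makes the C15 methyl, while the ring B methylene is inert.

**Step 9**
Reactants: 13 diene diol
Product: 14 14α,15α-epoxide diol
Conditions: 3-ClC6H4CO3H (1.0 equiv), NaHCO3, CH2Cl2, −20 °C
Reagents that add atoms: 3-chloroperoxybenzoic acid, OOC(=O)c1cccc(Cl)c1
Why: Prilezhaev epoxidation, faster at the electron-rich tetrasubstituted alkene than at the 1,1-disubstituted one; the peracid comes from the α-face, opposite to the neighbouring angular C19 methyl, which sets the C14–O bond α.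

**Step 10**
Reactants: 14 14α,15α-epoxide diol
Product: 15 triol (14α-OH, 15β-H, 3,22-diol)
Conditions: LiEt3BH (excess), THF, 65 °C; H2O
Reagents that add atoms: none
Why: SN2 hydride opening of the epoxide under trans-diaxial (Fürst–Plattner) control: axial attack at C15 from the β-face with inversion gives 15β-H with the methyl equatorial, and C14 (neopentyl, would need equatorial attack) keeps its α-oxygen as the tertiary alcohol.

**Step 11**
Reactants: 15 triol
Product: 16 target CNP0218659.1
Conditions: Dess–Martin periodinane (3 equiv), NaHCO3, CH2Cl2, rt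
Reagents that add atoms: none
Why: Dess–Martin oxidation of the two secondary alcohols at C3 and C22 to the ketones; the tertiary C14 alcohol and the alkene do not react and no stereocentre is touched.

**Compound list**
1 | geranyl bromide, (2E)-1-bromo-3,7-dimethylocta-2,6-diene | CC(C)=CCC/C(C)=C/CBr | starting material
2 | N-methoxy-N-methylacetamide | CC(=O)N(C)OC | starting material
3 | (4E)-N-methoxy-N,5,9-trimethyldeca-4,8-dienamide | CC(C)=CCC/C(C)=C/CCC(=O)N(C)OC | intermediate
4 | diepoxy amide, 3-[(2S,3S)-3-{2-[(2S)-3,3-dimethyloxiran-2-yl]ethyl}-3-methyloxiran-2-yl]-N-methoxy-N-methylpropanamide | CC1(C)O[C@H]1CC[C@]1(C)O[C@H]1CCC(=O)N(C)OC | intermediate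
5 | tert-butyl 5-bromopentanoate | CC(C)(C)OC(=O)CCCCBr | starting material
6 | sodium benzenesulfinate | [Na+].[O-]S(=O)c1ccccc1 | starting material
7 | tert-butyl 5-(phenylsulfonyl)pentanoate | CC(C)(C)OC(=O)CCCCS(=O)(=O)c1ccccc1 | intermediate
8 | acyclic tetraepoxide, tert-butyl 2,5-bis{3-[(2S,3S)-3-{2-[(2S)-3,3-dimethyloxiran-2-yl]ethyl}-3-methyloxiran-2-yl]propanoyl}-5-(phenylsulfonyl)pentanoate (pentanoate C2 = C11 and C5 = C14, epimer mixture) | CC1(C)O[C@H]1CC[C@]1(C)O[C@H]1CCC(=O)C(C(=O)OC(C)(C)C)CCC(S(=O)(=O)c1ccccc1)C(=O)CC[C@@H]1O[C@@]1(C)CC[C@@H]1OC1(C)C | intermediate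
9 | bis(trimethylsilyl enol ether) of 8 (C10–OSiMe3 and C15–OSiMe3; C10=C11 and C14=C15, E/Z mixture; not isolated) | CC1(C)O[C@H]1CC[C@]1(C)O[C@H]1CCC(O[Si](C)(C)C)=C(C(=O)OC(C)(C)C)CCC(S(=O)(=O)c1ccccc1)=C(O[Si](C)(C)C)CC[C@@H]1O[C@@]1(C)CC[C@@H]1OC1(C)C | intermediate
10 | tetracycle with rings A–D closed: 3S- and 22S-OSiMe3, C10 and C15 ketones, C11 bearing CO2tBu, C14 bearing SO2Ph (C11 and C14 configurations not assigned; both are erased later), 6β-Me, 7α-H, 19β-Me, 18α-H | O=C1CC[C@@H]2OC(C)(C)[C@@H](O[Si](C)(C)C)CC[C@@]2(C)C1(C(=O)OC(C)(C)C)CCC1(S(=O)(=O)c3ccccc3)C(=O)CC[C@@H]2OC(C)(C)[C@@H](O[Si](C)(C)C)CC[C@]21C | intermediate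
11 | keto sulfone diol: 3S,22S-diol, C10 ketone with 11α-H (C12 equatorial), C15 ketone, C14–SO2Ph (C14 not assigned) | O=C1CC[C@@H]2OC(C)(C)[C@@H](O)CC[C@@]2(C)[C@@H]1CCC1(S(=O)(=O)c3ccccc3)C(=O)CC[C@@H]2OC(C)(C)[C@@H](O)CC[C@]21C | intermediate
12 | bis(methylene) sulfone diol: C10=CH2 and C15=CH2, C14–SO2Ph (C14 not assigned) | C=C1CC[C@@H]2OC(C)(C)[C@@H](O)CC[C@@]2(C)[C@@H]1CCC1(S(=O)(=O)c3ccccc3)C(=C)CC[C@@H]2OC(C)(C)[C@@H](O)CC[C@]21C | intermediate
13 | diene diol: C10=CH2, C14=C15 tetrasubstituted alkene with 15-methyl, 3S,22S-diol | C=C1CC[C@@H]2OC(C)(C)[C@@H](O)CC[C@@]2(C)[C@@H]1CCC1=C(C)CC[C@@H]2OC(C)(C)[C@@H](O)CC[C@]21C | intermediate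
14 | 14α,15α-epoxide of 13 | C=C1CC[C@@H]2OC(C)(C)[C@@H](O)CC[C@@]2(C)[C@@H]1CC[C@@]13O[C@@]3(C)CC[C@@H]2OC(C)(C)[C@@H](O)CC[C@]21C | intermediate
15 | triol: 14α-OH, 15β-H (15-methyl equatorial), 3S,22S-diol, C10=CH2 | C=C1CC[C@@H]2OC(C)(C)[C@@H](O)CC[C@@]2(C)[C@@H]1CC[C@]1(O)[C@@H](C)CC[C@@H]2OC(C)(C)[C@@H](O)CC[C@]21C | intermediate
16 | CNP0218659.1 (6S,7S,11R,14S,15S,18S,19R; 3,22-dione) | C=C1CC[C@@H]2OC(C)(C)C(=O)CC[C@@]2(C)[C@@H]1CC[C@]1(O)[C@@H](C)CC[C@@H]2OC(C)(C)C(=O)CC[C@]21C | target

**Step count**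
Total steps: 11. Longest linear sequence: 10 (steps 1, 2, 4–11).

**Steps most likely to fail, with fallbacks**

Step 5. Two cascades must run in one flask, and each C–C closure joins a fully substituted enol carbon to a tertiary epoxonium carbon (vicinal quaternary centres); the sulfonyl enol ether is also a weak nucleophile. The fallback cyclises each half alone on a CH2-type nucleophile and links the bicycles afterwards. It sets out from 4. Lithiated methyl phenyl sulfone acylated by 4 gives the acyclic keto sulfone F1, which after silylation and the same Me3SiOTf cascade gives the bicyclic keto sulfone F2, now with only a tertiary centre at C14. In the same way lithiated tert-butyl acetate and 4 give the acyclic keto ester F3 and then the bicyclic keto ester F4. F2 is C-alkylated with excess 1,2-dibromoethane (K2CO3, DMF) to the bromoethyl sulfone F5, and the sodium enolate of F4 (NaH, NaI, DMF, 60 °C) is alkylated with F5. This comes back to the route at 10.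

Step 8. A tertiary allylic sulfone next to a quaternary carbon may ionise slowly, or hydride may go to the wrong allyl end; the methylenation before it (step 7) also has to work on a very hindered ketone. The fallback avoids both and sets out from 10. SmI2 (THF–HMPA, −78 °C) cleaves only the C14–S bond; the regio-defined samarium enolate is trapped with N-(5-chloropyridin-2-yl)triflimide as the enol triflate F6. CF3CO2H and then warm PhMe/DBU remove the tert-butyl ester, CO2 and the silyl groups to give the keto triflate F7. Ph3P=CH2 at the only ketone gives the methylene triflate F8. MeZnCl with Pd(PPh3)4 (Negishi coupling) puts the methyl on C15. This comes back to the route at 13.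

Step 10. Hydride must attack a tertiary epoxide carbon that has a syn-axial methyl; elimination to an allylic alcohol or no reaction are possible. The fallback sets out from 14. MgBr2·OEt2 (Et2O, −20 °C) opens the epoxide in the trans-diaxial sense with bromide at the more easily ionised C15, giving the bromohydrin F9 (15β-Br, 14α-OH). Bu3SnH with AIBN (PhH, 80 °C) then replaces bromine by hydrogen through the tertiary C15 radical, which takes hydrogen axially and leaves the methyl equatorial. This comes back to the route at 15.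

**Further compounds**
F1 | step 5 | acyclic keto sulfone, 1-(phenylsulfonyl)-4-[(2S,3S)-3-{2-[(2S)-3,3-dimethyloxiran-2-yl]ethyl}-3-methyloxiran-2-yl]butan-2-one | O=S(=O)(c1ccccc1)CC(=O)CC[C@@H]1O[C@@]1(C)CC[C@@H]1OC1(C)C
F2 | step 5 | bicyclic keto sulfone (ring C/D type): C15 ketone, C14–H bearing SO2Ph (epimerisable), 22S-OSiMe3, 19β-Me, 18α-H | O=S(=O)(c1ccccc1)C1C(=O)CC[C@@H]2OC(C)(C)[C@@H](O[Si](C)(C)C)CC[C@]21C
F3 | step 5 | acyclic keto ester, tert-butyl 3-oxo-5-[(2S,3S)-3-{2-[(2S)-3,3-dimethyloxiran-2-yl]ethyl}-3-methyloxiran-2-yl]pentanoate | CC(C)(C)OC(=O)CC(=O)CC[C@@H]1O[C@@]1(C)CC[C@@H]1OC1(C)C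
F4 | step 5 | bicyclic keto ester (ring A/B type): C10 ketone, C11–H bearing CO2tBu (epimerisable), 3S-OSiMe3, 6β-Me, 7α-H | CC(C)(C)OC(=O)C1C(=O)CC[C@@H]2OC(C)(C)[C@@H](O[Si](C)(C)C)CC[C@]21C
F5 | step 5 | bromoethyl sulfone: F2 carrying CH2CH2Br on C14 (C14 not assigned) | O=S(=O)(c1ccccc1)C1(CCBr)C(=O)CC[C@@H]2OC(C)(C)[C@@H](O[Si](C)(C)C)CC[C@]21C
F6 | step 8 | enol triflate: 10 with C14=C15–OSO2CF3 in place of the keto sulfone | O=C1CC[C@@H]2OC(C)(C)[C@@H](O[Si](C)(C)C)CC[C@@]2(C)C1(C(=O)OC(C)(C)C)CCC1=C(OS(=O)(=O)C(F)(F)F)CC[C@@H]2OC(C)(C)[C@@H](O[Si](C)(C)C)CC[C@]21C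
F7 | step 8 | keto triflate diol: C10 ketone with 11α-H, C14=C15–OSO2CF3, 3S,22S-diol | O=C1CC[C@@H]2OC(C)(C)[C@@H](O)CC[C@@]2(C)[C@@H]1CCC1=C(OS(=O)(=O)C(F)(F)F)CC[C@@H]2OC(C)(C)[C@@H](O)CC[C@]21C
F8 | step 8 | methylene triflate diol: C10=CH2, C14=C15–OSO2CF3, 3S,22S-diol | C=C1CC[C@@H]2OC(C)(C)[C@@H](O)CC[C@@]2(C)[C@@H]1CCC1=C(OS(=O)(=O)C(F)(F)F)CC[C@@H]2OC(C)(C)[C@@H](O)CC[C@]21C
F9 | step 10 | bromohydrin: 15β-bromo-14α-hydroxy, 15-methyl α, C10=CH2, 3S,22S-diol | C=C1CC[C@@H]2OC(C)(C)[C@@H](O)CC[C@@]2(C)[C@@H]1CC[C@]1(O)[C@@](Br)(C)CC[C@@H]2OC(C)(C)[C@@H](O)CC[C@]21C
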